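**Assumptions.** (i) The (R)-diarylprolinol silyl ether is assumed to give the (R) configuration at each α-carbon. This rests on the Hayashi–Jørgensen facial model, in which the enamine is attacked on the face opposite the bulky group. If the opposite sense is observed, the enantiomeric catalyst is used. (ii) Under mild Brønsted acid, vanillyl alcohol ionises to a p-hydroxybenzyl cation or p-quinone methide, so the phenols need no protection.

**Target check.** The target is a 2,3,4-trisubstituted THF.
- C2 (lignan C7) carries the guaiacyl group and is S.
- C3 (C8) carries CH2OH and is R.
- C4 (C8′) carries the guaiacylmethyl group and is R.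
- The aryl group is trans to CH2OH, and CH2OH and the benzyl group are cis.
- The C8/C8′ centres are therefore the (R,R) pair of (−)-secoisolariciresinol.

## Retrosynthesis
1. (+)-Lariciresinol (8) comes from (−)-secoisolariciresinol (7) by oxidative benzylic C–O ring closure. This is the only ring formed, and it is formed last. C7 is set thermodynamically as 2,3-trans.
2. 7 comes from NaBH4 reduction of the C2-symmetric (2R,3R)-2,3-dibenzylsuccinaldehyde (6).
3. 6 comes from two successive catalyst-controlled enamine α-benzylations of succinaldehyde (2) with vanillyl alcohol (3), via the mono-benzyl adduct 5. Together these set C8 and C8′.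
4. 2 is released from 2,5-dimethoxytetrahydrofuran (1).

## Route

**Step 1**
Reactants: 1, 2,5-dimethoxytetrahydrofuran
Product: 2, succinaldehyde (butanedial)
Conditions: H2O, 0.1 M HCl, 70 °C, 1 h; neutralise with NaHCO3, extract continuously with CH2Cl2; use the solution at once.
Reagents that add atoms: water, O
Why: Acid hydrolysis of the cyclic bis-acetal releases the dialdehyde and two MeOH. Succinaldehyde is an achiral bis-enamine donor.

**Step 2**
Reactants: 2, succinaldehyde (1.0 equiv); 3, vanillyl alcohol (4-(hydroxymethyl)-2-methoxyphenol, 1.0 equiv); 4, (R)-diphenylprolinol TMS ether
Product: 5, (R)-2-(4-hydroxy-3-methoxybenzyl)butanedial. It is not isolated and goes directly into step 3.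
Conditions: 4 (20 mol%), TFA (20 mol%), MeCN (0.1 M), 3 added by syringe pump over 10 h, 25 °C, then 2 h.
Reagents that add atoms: vanillyl alcohol (3), COc1cc(CO)ccc1O, supplies the ArCH2 group.
Why: Proposed new method: 4 condenses with one aldehyde of 2 to give an E-enamine whose bulky diaryl(silyloxy) group blocks one face. TFA ionises 3 to the electron-rich p-hydroxybenzyl cation or p-quinone methide, which the enamine attacks on the open face. Hydrolysis then releases the (R)-α-benzyl aldehyde. The closest known chemistry is Cozzi-type enamine SN1 α-benzylation with stabilised benzylic alcohols, organocatalytic 1,6-additions to p-quinone methides, and succinaldehyde as a donor in enamine catalysis. The new features are an unmasked vanillyl electrophile bearing a free phenol, and succinaldehyde used as a benzylation donor. Slow addition of 3 keeps its concentration low, which disfavours self-condensation and double benzylation at this stage.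

**Step 3**
Reactants: 5, mono-benzyl dialdehyde (crude, in the step 2 pot); 3, vanillyl alcohol (1.4 equiv); 4, (R)-diphenylprolinol TMS ether (a further 5 mol%)
Product: 6, (2R,3R)-2,3-bis(4-hydroxy-3-methoxybenzyl)butanedial
Conditions: 3 and TFA (20 mol%) added to the same pot, MeCN, 40 °C, 40 h.
Reagents that add atoms: vanillyl alcohol (3), COc1cc(CO)ccc1O, supplies the second ArCH2 group.
Why: Proposed new method: this is the same enamine SN1 benzylation applied to the remaining unsubstituted CH2CHO terminus of 5, which is the less hindered enamine site. The same catalyst face control sets the second centre as R, so the product is the C2-symmetric dl (R,R) dialdehyde rather than the meso one. The closest known reaction type is organocatalytic α-benzylation of aldehydes via enamine SN1, here with an α-branched aldehyde as the donor.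

**Step 4**
Reactants: 6, dialdehyde (crude, from step 3)
Product: 7, (−)-secoisolariciresinol, (2R,3R)-2,3-bis(4-hydroxy-3-methoxybenzyl)butane-1,4-diol
Conditions: cool the step 3 mixture to 0 °C and add MeOH and solid NaHCO3 (to neutralise TFA); then NaBH4 (4 equiv), −10 → 0 °C, 30 min; aqueous NH4Cl quench; chromatography (removes residual 3 and catalyst).
Reagents that add atoms: none (NaBH4 supplies only hydride; boron is not retained)
Why: Chemoselective hydride reduction of both aldehydes, run cold and short after removing the acid, limits epimerisation of the α-stereocentres. Phenols and aryl ethers are untouched, and no new stereocentre forms.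

**Step 5**
Reactants: 7, (−)-secoisolariciresinol
Product: 8, (+)-lariciresinol
Conditions: DDQ (0.9 equiv), anhydrous CH2Cl2, 0 °C, 1 h; then TFA (5 mol%), rt, 3 h; chromatography.
Reagents that add atoms: none (DDQ ends up as DDQH2)
Why: This is DDQ benzylic oxidation of a 4-alkylguaiacol to the p-quinone methide, followed by intramolecular oxa-Michael trapping; it is the biomimetic secoisolariciresinol-to-lariciresinol type of closure. The C9′–OH adds to C7 in a 5-exo closure, whereas the C9–OH would need a 4-membered ring and does not compete. The second arene is equivalent by symmetry, so either regiochemistry gives the same product. Reversible acid-promoted benzylic ionisation of the p-hydroxyaryl ether funnels C7 to the stable 2,3-trans isomer (7S). C8 and C8′ are untouched, and the cis CH2OH and benzyl groups carried by the (R,R) precursor end up cis on the ring, as in the target.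

## Compound list
1 | 2,5-dimethoxytetrahydrofuran | COC1CCC(OC)O1 | starting material
2 | succinaldehyde | O=CCC=O | intermediate
3 | vanillyl alcohol | COc1cc(CO)ccc1O | starting material
4 | (R)-diphenylprolinol trimethylsilyl ether (organocatalyst) | C[Si](C)(C)OC(c1ccccc1)(c1ccccc1)[C@H]1CCCN1 | starting material
5 | (R)-2-(4-hydroxy-3-methoxybenzyl)butanedial (formed in situ, not isolated) | O=C[C@H](Cc1ccc(O)c(OC)c1)CC=O | intermediate
6 | (2R,3R)-2,3-bis(4-hydroxy-3-methoxybenzyl)butanedial | COc1cc(C[C@@H](C=O)[C@H](C=O)Cc2ccc(O)c(OC)c2)ccc1O | intermediate
7 | (−)-secoisolariciresinol | COc1cc(C[C@@H](CO)[C@H](CO)Cc2ccc(O)c(OC)c2)ccc1O | intermediate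
8 | (+)-lariciresinol | COc1cc(C[C@H]2CO[C@H](c3ccc(O)c(OC)c3)[C@H]2CO)ccc1O | target

Atom balance:
- Step 1: C6H12O3 + H2O → C4H6O2 + 2 MeOH.
- Step 2: C4H6O2 + C8H10O3 → C12H14O4 + H2O.
- Step 3: C12H14O4 + C8H10O3 → C20H22O6 + H2O.
- Step 4: C20H22O6 + 4 H → C20H26O6.
- Step 5: C20H26O6 − 2 H → C20H24O6, which is lariciresinol.

**Total steps:** 5. **Longest linear sequence:** 5. Steps 2–4 can be run as one pot, so there are only three isolation points.

## Three steps most likely to fail
1. **Step 2 (proposed new method; step 3 repeats the same reaction and shares its failure modes).**
   - Failure modes: vanillyl alcohol self-condensation or N-benzylation of the catalyst, over-benzylation or incomplete conversion at the mono stage, low dl:meso selectivity, and catalyst-mediated α-epimerisation of 6.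
   - Fallback using known chemistry: protect the phenols as benzyl ethers and run the Hayashi–Jørgensen Michael addition of 3-(4-benzyloxy-3-methoxyphenyl)propanal to (E)-ArCH2CH=CHNO2. Use the catalyst enantiomer that gives the (R,R) series; the syn adduct corresponds to dl. Then reduce the aldehyde with NaBH4, convert CH2NO2 to CHO by Nef reaction and reduce it, and remove the benzyl groups by hydrogenolysis to give 7.
2. **Step 5.**
   - Failure modes: the second arene can also oxidise and close to the furofuran (pinoresinol type), the product's α-aryl ether C–H can over-oxidise, and C7 selectivity can be incomplete.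
   - Fallback: benzylate the phenols, mono-silylate one primary OH (NaH, TBSCl), and close the ring by Suárez 1,5-HAT cyclisation of the remaining alkoxy radical (PhI(OAc)2, I2, hv) at C7. Then remove TBS with TBAF and the benzyl groups with H2/Pd-C. Epimerise C7 to the trans isomer with acid if needed.
3. **Step 1 (with the dialdehyde handling in step 2).**
   - Failure modes: free succinaldehyde polymerises, and α-branched dialdehydes are configurationally labile.
   - Fallback: use 4,4-dimethoxybutanal (succinaldehyde mono-dimethyl acetal) as a masked donor. Benzylate once with the same catalyst, reduce to the alcohol, protect it as the TBS ether, hydrolyse the acetal, then benzylate and reduce a second time. This also gives a mono-TBS diol that is desymmetrised for step 5.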